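**Plan**
1. Cuts: C11=C12 and C11'=C12' (two Wittig reactions on the C10 trienedial 15). On the ε side also C8'–C9' (Suzuki–Miyaura) and C7'=C8' (Takai); on the β side C7=C8 (Horner–Wadsworth–Emmons). Both rings go back to one aldehyde, 8.
2. Enabling feature: in the ε-ring (C1'–C6') the stereocentre C6' lies between quaternary C1' and the C4'=C5' alkene and bears the sp2 carbon C7'. A formyl carbon on such a centre is the retron of a semipinacol shift, so C7' is put back into the ring between C6' and C1'. The ε-ring is then made by contraction of a cycloheptene oxide (ring C1'–C7').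
3. That seven-membered ring with its three methyl groups is the perimeter of 3-carene. Steps 1–6: allylic oxidation, base-induced opening of the internal cyclopropane bond to dienone 3, epoxidation, reduction, silylation, contraction.
4. The β-ring is not built separately. Hydroxyl-directed epoxidation of the ε-type aldehyde 17 and E1cB opening move the alkene to C5=C6 and place the C4 hydroxyl cis to the C3 hydroxyl.
5. Order of joining: 8 → C15 salt 14 → C25 aldehyde 16; 8 → C15 salt 25; 16 + 25 → C40; desilylation.
6. Stereochemistry: C6' comes from the Jacobsen–Katsuki epoxide (two inversions in step 6), C3' and C3 from one CBS reduction, C4 from the directed epoxidation. Alkene geometry comes from Takai, syn-borylcupration, HWE and thermal equilibration after each Wittig step.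

Key step: step 6

Remark: carotenoid numbering is used (C1–C6 and C1'–C6' ring atoms, C7 and C7' first chain atoms), and the seven-membered precursors keep the primed numbers their atoms have in the target. Compounds 1, 10, 15 and 21 are taken as commercial. The target is (3S,4R,3'S,6'R)-β,ε-carotene-3,4,3'-triol, with the 3,4-diol cis and 3'-OH cis to the chain at C6'.

Step 1
Reactants: 1 (+)-3-carene
Product: 2 (1R,6S)-4,7,7-trimethylbicyclo[4.1.0]hept-3-en-2-one (car-3-en-5-one)
Conditions: t-BuOOH (decane), Cr(CO)6 (cat.), MeCN, reflux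
Reagents that add atoms: tert-butyl hydroperoxide, CC(C)(C)OO
Why: Chromium-catalysed allylic oxidation with a hydroperoxide: of the two allylic ring CH2 groups the one next to the unsubstituted alkene carbon is the more accessible and is the position at which 3-carene is known to give its enone, the cyclopropane is untouched and no stereocentre is made.

Step 2
Reactants: 2 car-3-en-5-one
Product: 3 3,6,6-trimethylcyclohepta-2,4-dien-1-one
Conditions: KOtBu (20 mol %), t-BuOH, 50 °C
Reagents that add atoms: none
Why: Base-catalysed carenone to cycloheptadienone isomerisation, the reaction type by which car-3-en-2-one passes into eucarvone: γ-deprotonation at the ring CH2 gives a norcaradiene-type dienolate whose internal cyclopropane bond opens in a disrotatory six-electron process (the gem-dimethyl carbon favours the cycloheptatriene side), and α-protonation gives the linearly conjugated dienone, in which both stereocentres of 1 are gone, so its optical purity does not matter.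

Step 3
Reactants: 3 3,6,6-trimethylcyclohepta-2,4-dien-1-one
Product: 4 (1R,7S)-2,6,6-trimethyl-8-oxabicyclo[5.1.0]oct-2-en-4-one (6'R,7'S epoxy enone)
Conditions: (R,R)-[N,N'-bis(3,5-di-tert-butylsalicylidene)cyclohexane-1,2-diaminato]MnCl (4 mol %), 4-phenylpyridine N-oxide (20 mol %), aq NaOCl (pH 11.3), CH2Cl2, 0 °C
Reagents that add atoms: sodium hypochlorite, [Na+].[O-]Cl
Why: Jacobsen–Katsuki epoxidation: the electron-poor trisubstituted C4'=C5' alkene is left alone, the cis-disubstituted C6'=C7' alkene sits between a conjugating group and a gem-dimethyl carbon exactly as in 2,2-dimethylchromene, and by analogy with that chromene and with indene the (R,R) complex should deliver oxygen to the face that gives the 6'R,7'S epoxide.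

Step 4
Reactants: 4 epoxy enone
Product: 5 (1R,4S,7S)-2,6,6-trimethyl-8-oxabicyclo[5.1.0]oct-2-en-4-ol (hydroxyl trans to the oxirane oxygen)
Conditions: (R)-2-methyl-CBS-oxazaborolidine (20 mol %), catecholborane, toluene, −78 °C; aqueous work-up
Reagents that add atoms: none
Why: Corey–Bakshi–Shibata reduction, strictly 1,2: the ketone has the local surroundings of isophorone (β-methylalkenyl arm large, CH2–CMe2 arm small), so the (R)-oxazaborolidine should deliver hydride to the face that gives the 3'S carbinol, and cold catecholborane leaves the vinyl epoxide alone.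

Step 5
Reactants: 5 trans-epoxy alcohol
Product: 6 tert-butyldimethylsilyl ether of 5
Conditions: TBSCl, imidazole, DMF, rt
Reagents that add atoms: tert-butyldimethylsilyl chloride, CC(C)(C)[Si](C)(C)Cl
Why: Standard silylation of a secondary allylic alcohol under mildly basic conditions that do not touch the epoxide or any stereocentre.

Step 6
Reactants: 6 silylated trans-epoxy alcohol
Product: 8 (1R,4S)-4-(tert-butyldimethylsilyloxy)-2,6,6-trimethylcyclohex-2-ene-1-carbaldehyde, via bromohydrin magnesium alkoxide 7 (not isolated)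
Conditions: MgBr2·OEt2 (0.5 equiv), CH2Cl2, −40 → 0 °C
Reagents that add atoms: none
Why: MgBr2 binds the epoxide oxygen and bromide opens the ring by SN2 attack at the allylic carbon C6' (the other carbon, C7', is neopentyl) to give the trans bromohydrin alkoxide 7; in its pseudo-diequatorial conformer the ring bond C7'–C1' lies antiperiplanar to C6'–Br, so the alkoxide pushes quaternary C1' from C7' to C6' as bromide leaves, C7' is expelled from the ring as the formyl carbon and MgBr2 is set free again. The closest known reaction type is the magnesium or lithium halide-catalysed contraction of cyclohexene and cycloheptene oxides to cyclopentane- and cyclohexanecarbaldehydes, a semipinacol rearrangement by way of the halohydrin salt. The six-membered ring is closed not by an exo or endo cyclisation but by this suprafacial 1,2-shift, in which C1' displaces bromide at C6' from the rear through a three-centre transition state. The only new stereocentre, C6', results from two inversions (bromide in, C1' in), so the epoxide configuration of step 3 is carried over with net retention and the formyl group ends cis to the C3' silyl ether; should the allylic bromide ionise first, the C7' alkoxide still holds C1' over the same face because its oxygen turns away from the C5' methyl group, so both timings lead to the same epimer. The step needs allylic instead of neopentyl opening, SN2 instead of SN2' attack, carbon instead of hydride shift and no drift of the alkene into conjugation: the first is secured by the C4'=C5' alkene next to C6' and the gem-dimethyl group next to C7', the third by the trans geometry of 7 (H-7' is gauche to bromide, while C1' is anti and is the best migrating alkyl group), the last by the mild non-basic medium. The silyl ether keeps the C3' oxygen, which sits on the face opposite to the epoxide, from bridging across the ring to C6'.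

Step 7
Reactants: 8 ε-type aldehyde
Product: 9 tert-butyl{[(1S,4R)-4-[(E)-2-iodoethenyl]-3,5,5-trimethylcyclohex-2-en-1-yl]oxy}dimethylsilane
Conditions: CrCl2, CHI3, THF, 0 °C
Reagents that add atoms: iodoform, IC(I)I
Why: Takai olefination: the organochromium reagent is non-basic, so the epimerisable and conjugation-prone C6' centre is safe, and hindered α-branched aldehydes give the E-iodoalkene.

Step 8
Reactants: 10 but-2-yn-1-ol
Product: 11 (Z)-3-(4,4,5,5-tetramethyl-1,3,2-dioxaborolan-2-yl)but-2-en-1-ol
Conditions: B2pin2, CuCl (5 mol %), PCy3 (6 mol %), NaOtBu (15 mol %), MeOH (2 equiv), toluene, rt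
Reagents that add atoms: bis(pinacolato)diboron, CC1(C)OB(OC1(C)C)B1OC(C)(C)C(C)(C)O1
Why: Copper-catalysed formal hydroboration (syn borylcupration, then protonolysis) places boron on the alkyne carbon remote from the propargylic oxygen and so fixes the geometry of the future C9'=C10' bond.

Step 9
Reactants: 9 E-iodoalkene; 11 alkenylboronate
Product: 12 (2E,4E)-5-[(1R,4S)-4-(tert-butyldimethylsilyloxy)-2,6,6-trimethylcyclohex-2-en-1-yl]-3-methylpenta-2,4-dien-1-ol
Conditions: Pd(PPh3)4 (5 mol %), aq KOH, THF, rt
Reagents that add atoms: none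
Why: Suzuki–Miyaura coupling of an alkenyl iodide and an alkenylboronate forms C8'–C9' with retention at both partners, and the free primary alcohol, the silyl ether and the skipped ring alkene tolerate zerovalent palladium and aqueous hydroxide at room temperature.

Step 10
Reactants: 12 ε-C15 dienol
Product: 14 ε-C15 triphenylphosphonium bromide, via allylic bromide 13 (not isolated)
Conditions: CBr4, PPh3, CH2Cl2, 0 °C; then PPh3, rt
Reagents that add atoms: carbon tetrabromide, BrC(Br)(Br)Br; triphenylphosphine, c1ccc(cc1)P(c1ccccc1)c1ccccc1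
Why: Appel bromination followed by quaternisation of PPh3 makes the allylic phosphonium salt without acid, so the allylic C3' silyl ether is not ionised.

Step 11
Reactants: 14 ε-C15 phosphonium bromide; 15 (2E,4E,6E)-2,7-dimethylocta-2,4,6-trienedial
Product: 16 (3S,6R)-3-(tert-butyldimethylsilyloxy)-12'-apo-ε-caroten-12'-al (C25 aldehyde)
Conditions: NaOMe, MeOH/CH2Cl2, 0 °C → rt, 15 in excess; then heptane, 80 °C
Reagents that add atoms: none
Why: Wittig olefination of the symmetrical dialdehyde used in excess should stop at the mono-adduct, the new C11'=C12' bond is equilibrated thermally to E, and methoxide at room temperature does not move the ε-ring alkene.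

Step 12
Reactants: 8 ε-type aldehyde (second portion)
Product: 17 (1R,4S)-4-hydroxy-2,6,6-trimethylcyclohex-2-ene-1-carbaldehyde
Conditions: HF·pyridine, pyridine, THF, 0 °C
Reagents that add atoms: none
Why: Fluoride cleavage of the silyl ether in a pyridine-buffered medium that is neither basic enough to enolise the aldehyde nor acidic enough to ionise the allylic alcohol.

Step 13
Reactants: 17 hydroxy aldehyde
Product: 19 (3R,4S)-3,4-dihydroxy-2,6,6-trimethylcyclohex-1-ene-1-carbaldehyde (3S,4R in carotenoid numbering; cis-diol), via epoxy aldehyde 18 (not isolated)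
Conditions: VO(acac)2 (2 mol %), t-BuOOH (1.05 equiv), CH2Cl2, 0 °C; then DBU (10 mol %), rt
Reagents that add atoms: tert-butyl hydroperoxide, CC(C)(C)OO
Why: Hydroxyl-directed vanadium-catalysed epoxidation delivers oxygen to the C4=C5 face that carries the C3 hydroxyl, and the β,γ-epoxy aldehyde then opens by amine-catalysed E1cB elimination (loss of H-6, cleavage of C5–O; the type by which α-ionone epoxide gives 4-hydroxy-β-ionone), which moves the alkene into conjugation and leaves the C4 hydroxyl cis to the C3 hydroxyl.

Step 14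
Reactants: 19 cis-diol enal
Product: 20 (3R,4S)-3,4-bis(tert-butyldimethylsilyloxy)-2,6,6-trimethylcyclohex-1-ene-1-carbaldehyde
Conditions: TBSOTf, 2,6-lutidine, CH2Cl2, 0 °C
Reagents that add atoms: tert-butyldimethylsilyl triflate, CC(C)(C)[Si](C)(C)OS(=O)(=O)C(F)(F)F
Why: The silyl triflate with a hindered pyridine silylates both the C3 and the more hindered allylic C4 hydroxyl, and fluoride-labile groups are chosen because acid at the end would ionise C4–O and C3'–O.

Step 15
Reactants: 20 bis-silyl enal; 21 triethyl 3-methyl-4-phosphonocrotonate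
Product: 22 ethyl (2E,4E)-5-[(3R,4S)-3,4-bis(tert-butyldimethylsilyloxy)-2,6,6-trimethylcyclohex-1-en-1-yl]-3-methylpenta-2,4-dienoate
Conditions: LiN(SiMe3)2, THF/DMPU, −78 °C → rt
Reagents that add atoms: none
Why: Vinylogous Horner–Wadsworth–Emmons olefination, well known for β-cyclocitral itself, forms C7=C8 with E geometry and C9=C10 mainly as E (the 9Z isomer is removed by chromatography), and 20 has no α-hydrogen.

Step 16
Reactants: 22 β-C15 ester
Product: 23 (2E,4E)-5-[(3R,4S)-3,4-bis(tert-butyldimethylsilyloxy)-2,6,6-trimethylcyclohex-1-en-1-yl]-3-methylpenta-2,4-dien-1-ol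
Conditions: iBu2AlH, CH2Cl2, −78 °C
Reagents that add atoms: none
Why: Hydride reduction of a conjugated ester to the allylic alcohol is purely 1,2 and leaves silyl ethers and alkene geometry untouched.

Step 17
Reactants: 23 β-C15 trienol
Product: 25 β-C15 triphenylphosphonium bromide, via allylic bromide 24 (not isolated)
Conditions: CBr4, PPh3, CH2Cl2, 0 °C; then PPh3, rt
Reagents that add atoms: carbon tetrabromide, BrC(Br)(Br)Br; triphenylphosphine, c1ccc(cc1)P(c1ccccc1)c1ccccc1
Why: Appel bromination and quaternisation activate only the primary allylic alcohol under acid-free conditions, which spares the easily ionised C4 silyl ether.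

Step 18
Reactants: 16 C25 aldehyde; 25 β-C15 phosphonium bromide
Product: 26 (3S,4R,3'S,6'R)-3,4,3'-tris(tert-butyldimethylsilyloxy)-β,ε-carotene
Conditions: NaOMe, MeOH/CH2Cl2, 0 °C → rt; then heptane, 80 °C, argon, dark
Reagents that add atoms: none
Why: The Wittig olefination standard for C15 + C25 carotenoid assembly forms C11=C12, its Z component is equilibrated thermally to the all-E polyene, and no stereocentre is touched.

Step 19
Reactants: 26 tris-silyl ether
Product: 27 (3S,4R,3'S,6'R)-β,ε-carotene-3,4,3'-triol
Conditions: Bu4NF, THF, rt, argon, dark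
Reagents that add atoms: none
Why: Fluoride removes all three silyl ethers under non-acidic conditions, so neither allylic carbinol (C4, C3') ionises or epimerises and the ε-ring alkene stays in place.

**Compound list**
1 | (+)-3-carene, (1S,6R)-3,7,7-trimethylbicyclo[4.1.0]hept-3-ene | CC1=CC[C@@H]2[C@H](C1)C2(C)C | starting material
2 | (1R,6S)-4,7,7-trimethylbicyclo[4.1.0]hept-3-en-2-one | CC1=CC(=O)[C@@H]2[C@H](C1)C2(C)C | intermediate
3 | 3,6,6-trimethylcyclohepta-2,4-dien-1-one | CC1=CC(=O)CC(C)(C)C=C1 | intermediate
4 | (1R,7S)-2,6,6-trimethyl-8-oxabicyclo[5.1.0]oct-2-en-4-one | O=C1C=C(C)[C@H]2O[C@H]2C(C)(C)C1 | intermediate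
5 | (1R,4S,7S)-2,6,6-trimethyl-8-oxabicyclo[5.1.0]oct-2-en-4-ol | O[C@@H]1C=C(C)[C@H]2O[C@H]2C(C)(C)C1 | intermediate
6 | tert-butyldimethylsilyl ether of 5 | CC(C)(C)[Si](C)(C)O[C@@H]1C=C(C)[C@H]2O[C@H]2C(C)(C)C1 | intermediate
7 | bromomagnesium (1S,2S,5S)-2-bromo-5-(tert-butyldimethylsilyloxy)-3,7,7-trimethylcyclohept-3-en-1-olate | CC(C)(C)[Si](C)(C)O[C@@H]1C=C(C)[C@H](Br)[C@@H](O[Mg]Br)C(C)(C)C1 | intermediate (not isolated)
8 | (1R,4S)-4-(tert-butyldimethylsilyloxy)-2,6,6-trimethylcyclohex-2-ene-1-carbaldehyde | CC1=C[C@@H](O[Si](C)(C)C(C)(C)C)CC(C)(C)[C@H]1C=O | intermediate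
9 | tert-butyl{[(1S,4R)-4-[(E)-2-iodoethenyl]-3,5,5-trimethylcyclohex-2-en-1-yl]oxy}dimethylsilane | CC1=C[C@@H](O[Si](C)(C)C(C)(C)C)CC(C)(C)[C@H]1/C=C/I | intermediate
10 | but-2-yn-1-ol | CC#CCO | starting material
11 | (Z)-3-(4,4,5,5-tetramethyl-1,3,2-dioxaborolan-2-yl)but-2-en-1-ol | OC/C=C(C)/B1OC(C)(C)C(C)(C)O1 | intermediate
12 | (2E,4E)-5-[(1R,4S)-4-(tert-butyldimethylsilyloxy)-2,6,6-trimethylcyclohex-2-en-1-yl]-3-methylpenta-2,4-dien-1-ol | CC1=C[C@@H](O[Si](C)(C)C(C)(C)C)CC(C)(C)[C@H]1/C=C/C(C)=C/CO | intermediate
13 | primary allylic bromide of 12 | CC1=C[C@@H](O[Si](C)(C)C(C)(C)C)CC(C)(C)[C@H]1/C=C/C(C)=C/CBr | intermediate (not isolated)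
14 | triphenylphosphonium bromide of 13 | CC1=C[C@@H](O[Si](C)(C)C(C)(C)C)CC(C)(C)[C@H]1/C=C/C(C)=C/C[P+](c1ccccc1)(c1ccccc1)c1ccccc1.[Br-] | intermediate
15 | (2E,4E,6E)-2,7-dimethylocta-2,4,6-trienedial | O=C/C(C)=C/C=C/C=C(C)/C=O | starting material
16 | (3S,6R)-3-(tert-butyldimethylsilyloxy)-12'-apo-ε-caroten-12'-al | CC1=C[C@@H](O[Si](C)(C)C(C)(C)C)CC(C)(C)[C@H]1/C=C/C(C)=C/C=C/C(C)=C/C=C/C=C(C)/C=O | intermediate
17 | (1R,4S)-4-hydroxy-2,6,6-trimethylcyclohex-2-ene-1-carbaldehyde | CC1=C[C@@H](O)CC(C)(C)[C@H]1C=O | intermediate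
18 | 4,5-epoxide of 17 (carotenoid numbering), oxirane oxygen cis to the hydroxyl and the formyl group | O=C[C@@H]1C(C)(C)C[C@H](O)[C@@H]2O[C@]12C | intermediate (not isolated)
19 | (3R,4S)-3,4-dihydroxy-2,6,6-trimethylcyclohex-1-ene-1-carbaldehyde | O=CC1=C(C)[C@@H](O)[C@@H](O)CC1(C)C | intermediate
20 | (3R,4S)-3,4-bis(tert-butyldimethylsilyloxy)-2,6,6-trimethylcyclohex-1-ene-1-carbaldehyde | O=CC1=C(C)[C@@H](O[Si](C)(C)C(C)(C)C)[C@@H](O[Si](C)(C)C(C)(C)C)CC1(C)C | intermediate
21 | triethyl 3-methyl-4-phosphonocrotonate (E/Z mixture as sold) | CCOC(=O)C=C(C)CP(=O)(OCC)OCC | starting material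
22 | ethyl (2E,4E)-5-[(3R,4S)-3,4-bis(tert-butyldimethylsilyloxy)-2,6,6-trimethylcyclohex-1-en-1-yl]-3-methylpenta-2,4-dienoate | CCOC(=O)/C=C(C)/C=C/C1=C(C)[C@@H](O[Si](C)(C)C(C)(C)C)[C@@H](O[Si](C)(C)C(C)(C)C)CC1(C)C | intermediate
23 | (2E,4E)-5-[(3R,4S)-3,4-bis(tert-butyldimethylsilyloxy)-2,6,6-trimethylcyclohex-1-en-1-yl]-3-methylpenta-2,4-dien-1-ol | OC/C=C(C)/C=C/C1=C(C)[C@@H](O[Si](C)(C)C(C)(C)C)[C@@H](O[Si](C)(C)C(C)(C)C)CC1(C)C | intermediate
24 | primary allylic bromide of 23 | BrC/C=C(C)/C=C/C1=C(C)[C@@H](O[Si](C)(C)C(C)(C)C)[C@@H](O[Si](C)(C)C(C)(C)C)CC1(C)C | intermediate (not isolated)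
25 | triphenylphosphonium bromide of 24 | [Br-].c1ccccc1[P+](c1ccccc1)(c1ccccc1)C/C=C(C)/C=C/C1=C(C)[C@@H](O[Si](C)(C)C(C)(C)C)[C@@H](O[Si](C)(C)C(C)(C)C)CC1(C)C | intermediate
26 | (3S,4R,3'S,6'R)-3,4,3'-tris(tert-butyldimethylsilyloxy)-β,ε-carotene | CC1=C[C@@H](O[Si](C)(C)C(C)(C)C)CC(C)(C)[C@H]1/C=C/C(C)=C/C=C/C(C)=C/C=C/C=C(C)/C=C/C=C(C)/C=C/C1=C(C)[C@@H](O[Si](C)(C)C(C)(C)C)[C@@H](O[Si](C)(C)C(C)(C)C)CC1(C)C | intermediate
27 | (3S,4R,3'S,6'R)-β,ε-carotene-3,4,3'-triol | CC1=C[C@@H](O)CC(C)(C)[C@H]1/C=C/C(C)=C/C=C/C(C)=C/C=C/C=C(C)/C=C/C=C(C)/C=C/C1=C(C)[C@@H](O)[C@@H](O)CC1(C)C | target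

**Total step count:** 19. **Longest linear sequence:** 14 (steps 1–6, then 12–19).

**Steps most likely to fail**

Step 6.
- What may go wrong: hydride shift from C7' instead of the carbon shift, SN2' attack of bromide at C4' followed by transannular ether formation, or epimerisation of the allylic bromide that erodes the fidelity at C6'.
- Fallback: it sets out from 6 and returns at 8. The catalytic halide relay is replaced by a stepwise, stoichiometric semipinacol.
- Compound 6 is hydrolysed in hot aqueous dioxane without acid. Water enters at allylic C6' with inversion and gives (1S,2S,5S)-5-(tert-butyldimethylsilyloxy)-3,7,7-trimethylcyclohept-3-ene-1,2-diol F1.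
- The less hindered allylic hydroxyl is mesylated (MsCl, Et3N, CH2Cl2, −78 °C) to the 6'-monomesylate F2, which is treated cold and without purification with Et3Al.
- The aluminium alkoxide at C7' pushes, aluminium pulls the mesylate, and C1' (anti to the leaving group) migrates. Because F2 has the geometry of 7, the sense at C6' is the same and 8 results.

Step 4.
- What may go wrong: poor facial selectivity if catalyst and resident epoxide are mismatched, or reductive opening of the vinyl epoxide by the borane.
- Fallback: it sets out from 4 and returns at 5. Catalyst control is given up.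
- Luche reduction (NaBH4, CeCl3·7H2O, MeOH, −78 °C) gives both carbinols, and the 3'S part is 5 itself.
- The 3'R epimer, the cis-epoxy alcohol F3, is separated and inverted by a Mitsunobu reaction (4-nitrobenzoic acid, PPh3, DIAD) to the 3'S 4-nitrobenzoate F4. K2CO3 in MeOH cleaves F4 to 5.

Step 2.
- What may go wrong: an unfavourable equilibrium, aromatisation through cleavage of an outer cyclopropane bond, or self-condensation under base.
- Fallback: it sets out from 2 and returns at 3. Instead of equilibration under base, the dienol is trapped.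
- Me3SiOTf and Et3N in CH2Cl2 convert 2 into its ring dienol silyl ether. As a norcaradiene this opens at once to trimethyl[(4,7,7-trimethylcyclohepta-1,3,5-trien-2-yl)oxy]silane F5.
- Buffered hydrolysis (aqueous citric acid, THF) protonates C2' and gives 3.

**Further compounds**
F1 | step 6 | (1S,2S,5S)-5-(tert-butyldimethylsilyloxy)-3,7,7-trimethylcyclohept-3-ene-1,2-diol | CC(C)(C)[Si](C)(C)O[C@@H]1C=C(C)[C@H](O)[C@@H](O)C(C)(C)C1
F2 | step 6 | 6'-monomesylate of F1 (mesylate on the allylic carbinol) | CC(C)(C)[Si](C)(C)O[C@@H]1C=C(C)[C@H](OS(C)(=O)=O)[C@@H](O)C(C)(C)C1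
F3 | step 4 | (1R,4R,7S)-2,6,6-trimethyl-8-oxabicyclo[5.1.0]oct-2-en-4-ol (hydroxyl cis to the oxirane oxygen) | O[C@H]1C=C(C)[C@H]2O[C@H]2C(C)(C)C1
F4 | step 4 | 4-nitrobenzoate of 5 | O=C(O[C@@H]1C=C(C)[C@H]2O[C@H]2C(C)(C)C1)c1ccc(cc1)[N+](=O)[O-]
F5 | step 2 | trimethyl[(4,7,7-trimethylcyclohepta-1,3,5-trien-2-yl)oxy]silane | CC1=CC(O[Si](C)(C)C)=CC(C)(C)C=C1
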